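The leftover Q at the 5.00 min reading of the ash run is my starting point, since that Q can still become D while D is fading.

| flask | Q | E | remark | time | volume of the second phase over the first |
|---|---|---|---|---|---|
| ash | 0.17 M | 1.4 M | run made earlier |  |  |
| flask | 0.35 M | 1.40 M |  | 12 min | 0.50 |

ash run (percent of the Q charged): time / min: D / % = 0.833: 42.0; 1.33: 59.6; 2.50: 79.4; 5.00: 87.6; 10.0: 78.8

(readings scatter by 0.3 percentage points)

- in the second phase: E; everything else is in the first
- charges count per volume of the first phase; a concentration in a rate is the amount of a species over the volume of its own phase; every rate counts per litre of the first phase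
- the earlier runs hold the two phases in the same ratio of volumes as the flask asked about

- Friday's: doubling the amount of E, all else as stated
- Wednesday's: doubling the transfer coefficient of E, all else as stated

- how much D there is at 12 min, in percent of the Q charged
- the change that raises the amount of D at 12 min, in percent of the Q charged most ("none" if none brings more than 2 percentage points) (Friday's / Wednesday's / none)
- amount of D at 12 min, in percent of the Q charged, after Wednesday's

I solve the curve at both ends and join them. At the early end, I take whatever is not yet read as D to be Q still waiting, and the first two ash readings give a rise constant:

rise constant = ln(waiting Q at 0.833 min / waiting Q at 1.33 min) / interval = 0.728 min⁻¹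

This puts the leftover Q of the ash run at 5.00 min at 2.63 % of the charge. At the late end, I add that leftover to the D read there and follow the sum down to the last reading:

fade constant = ln((D + leftover Q) / last D) / interval = 0.0271 min⁻¹

The fade constant is the first-order rate, read from the ash run with the scatter of its readings, at which D shrinks once Q has stopped feeding it. The rise is much faster than the fade, so the two ends of the ash curve join in an estimated peak near 4.70 min, at about 88.0 %. After that, the ash tail halves every 25.6 min.

The flask charges twice the Q of the ash run, but its 0.35 M is still less than the 1.40 M of E, so Q is the limiting reagent. I assume the flask, in percent of its own charge, follows the ash run, and 12 min is later than the ash peak, so I carry the last ash reading forward: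

D at 12 min = 78.8 % × exp(−fade constant × 2.00 min) = 74.6 %

The forecast says 77 %, between 70 % and 81 %, which is 2.4 percentage points above my figure. It gives 76.5 % after Wednesday's and names none as the best change, holding that “Faster transfer barely matters, since transfer is not limiting”.

The flask gives 74.1 % and the best change is none: Friday's moves D by −1.1 points, and Wednesday's moves it by −0.14 points, to 74.0 %.

    Q + L → D (k = 0.0120 L mol⁻¹ s⁻¹)
    L ⇌ E, rate k2*([L] - [E]/K2) per volume of the first phase (partition coefficient = 0.440, kL = 0.0200 s⁻¹)
    D → G (k = 4.60 × 10⁻⁴ s⁻¹)
    Q + D → Z (k = 3.50 × 10⁻⁴ L mol⁻¹ s⁻¹)

At 12 min the flask has 0.045 % of its Q left, so from there on I apply the fade constant by itself. Over the further 38.0 min, it takes the 74.1 % down to 26.5 %. The same flask left until 50 min holds 26.0 % of D, with 73.0 % as G.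

(The numbers in the tables stem from a simulated flask on assumed constants, and the scatter is random.)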